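## Structural features

The target is a flavone: a benzene ring A fused through C4a–C8a to a 4-pyranone ring C, which carries an unsubstituted phenyl ring B at C2. Ring A has no C–H left, since C5, C6, C7 and C8 each bear a methoxyl and the other two carbons are the ring-fusion atoms. Ring C carries the fifth methoxyl at C3, next to the C4 carbonyl. The target has no stereocentre; the only stereocentres of the route are the adjacent C2 and C3 of the 2,3-dihydro stage, and both become sp2 before the end, so no stereocontrol is needed. The fragile points are the C5 methoxyl peri to the C4 carbonyl (chelation-assisted demethylation by protic or Lewis acids), the very electron-rich ring A (oxidation to quinones, easy ionisation of benzylic positions) and the O1–C2 bond of dihydro intermediates, which opens by β-elimination under base. The real difficulty is the hexasubstituted ring A with its unbroken C5–C8 oxygenation, together with the oxygen at C3 of a pyranone flanked by the peri methoxyl. The key step uses the fact that C4 (carbonyl) and C3 (oxygen-bearing) are neighbouring oxidised carbons of ring C: in the 2,3-dihydro form this is an α-ketol, the product of joining two aldehyde carbons after polarity reversal of one.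

## Logic of the disconnections

12 ⇒ 11. The O–CH3 bond of the C3 methoxyl is cut. This lets the C3 oxygen travel as the free enolic hydroxyl that the ring-forming chemistry produces, while the four ring-A ethers come from the starting material. The forward step must alkylate a hindered enolic hydroxyl next to the C4 carbonyl, which is easy once every other oxygen is capped.

11 ⇒ 10. No skeletal bond is cut; the C2=C3 double bond is taken back to the dihydro level, so that C3 becomes a carbinol carbon beside the C4 ketone. This exposes the α-ketol and creates two stereocentres that need not be controlled. The forward step must remove two hydrogens from a base-sensitive ketol without loss of the C5 methyl group.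

10 ⇒ 9. The C3–C4 bond is cut, which opens ring C and leaves an aryl aldehyde (C4) and an aliphatic aldehyde (C3) joined by the O1–C2 ether. Both carbons are electrophilic in 9, so their union needs umpolung of one of them, which a carbene catalyst provides without stoichiometric reagents. The gain is the whole pyranone ring and the C3 oxygen from one C–C bond. The forward step must make C4 the acyl anion equivalent and let it attack C3 faster than fragmentation, aldol closure or dimerisation.

9 ⇒ 8. Both aldehyde carbons are taken back to primary carbinols. 9 contains a labile α-aryloxy-α-phenyl aldehyde and is best made immediately before use from a stable precursor. The forward step must oxidise two primary alcohols, stop at the aldehyde, and avoid both acid (benzylic carbinol on a trialkoxyphenyl ring) and base (enolisable aldehyde).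

8 ⇒ 7. The two carbinols are traced to an aryl aldehyde and a methyl ester, which one hydride reagent reduces together, so no protecting group is needed. The forward step must reduce completely without cleaving the benzylic O1–C2 ether.

7 ⇒ 5 + 6. The O1–C2 bond is cut, separating the ring-A fragment from the C2/C3/ring-B fragment; this is the only convergent point of the route. The forward step is an SN2 reaction of a hindered, hydrogen-bonded phenoxide at a secondary benzylic α-bromo ester, and it must stop before the acidic α-CH of 7 attacks the formyl group.

5 ⇒ 4. The bond between ring A and the formyl carbon (C4a–C4) is cut. The single unsubstituted ring carbon of 4 is ortho to the hydroxyl, so there is no regiochemical question. The forward step needs a formylation mild enough for an oxidation-prone ring.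

4 ⇒ 1. The aryl C–O bond of the future O1 is cut. The two C–H positions of 1 are equivalent and each lies ortho to a methoxyl, so directed metalation gives one aryl anion. The forward step must monolithiate and then oxidise the aryl–boron bond without oxidising the electron-rich phenol.

## Other disconnections considered

Alternative 1: The cut falls on the aryl C6–O and C8–O bonds. Forward, 6,8-dibromo-5-hydroxy-3,7-dimethoxyflavone A2 would be heated with NaOMe and CuBr in DMF/methanol, so that both bromides are exchanged for methoxyl in an Ullmann-type substitution through aryl–copper intermediates. The product of this step would be 5-hydroxy-3,6,7,8-tetramethoxyflavone A1, and methylation of the chelated 5-hydroxyl of A1 would finish 12. A2 should come from dibromination of 5-hydroxy-3,7-dimethoxyflavone A3, and A3 from partial methylation of commercial galangin A4, whose 5-hydroxyl is shielded from alkylation by its hydrogen bond to the carbonyl.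
- In favour: the flavonol skeleton with its C3 oxygen is bought in A4, ring A is edited at its two innately nucleophilic positions, and no sensitive aldehyde appears.
- Against: two substitutions at hindered positions of an electron-rich ring need hot alkoxide, which invites protodebromination and methoxide attack at C2 of the pyranone. The last methylation must also overcome the hydrogen bond of the 5-hydroxyl.
- Comparison: on step economy the alternative is clearly better (about four steps against eight). On structure it keeps the skeleton and adjusts substituents, whereas the chosen plan builds ring C and takes ring-A oxygenation unambiguously from 1. On mechanism it needs two copper-mediated C–O couplings where the chosen plan needs one metal-free C–C bond; copper methoxylation of bromoarenes is an established reaction type, so the alternative's key step is at least as safe as the untested cyclisation of 9.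

Alternative 2: The cuts are C4a–C4, C4–C3 and O1–C2, with carbon monoxide A8 as C4. Forward, 2-iodo-3,4,5,6-tetramethoxyphenol A6, which is one iodination away from 4, would react with A8 and phenylacetylene A7 under PdCl2(PPh3)2 in diethylamine. Zerovalent palladium inserts into the aryl–iodine bond of A6, A8 inserts to an acylpalladium species, coupling with A7 gives an ynone, and the phenol oxygen adds to the phenyl-bearing alkyne carbon in a six-endo sense. The product would be 5,6,7,8-tetramethoxyflavone A5.
- In favour: three bonds and ring C form in one operation from simple pieces, and it shares 4 with the chosen plan.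
- Against: A5 lacks the C3 oxygen, so a later C3 hydroxylation (for example dioxirane epoxidation of C2=C3 and rearrangement to 11) and a methylation must follow. Oxidative addition to a doubly ortho-substituted, electron-rich aryl iodide is slow. Direct coupling of A6 with A7 without insertion of A8, and five-exo instead of six-endo closure of the ynone, would compete, and A8 is a toxic gas.
- Comparison: on convergence and step count the alternative is the better plan (about five steps from 1 against eight). On structure the chosen plan fits better, because the acyloin union delivers the C3 oxygen as part of ring closure rather than adding it to a finished pyranone. On mechanism, palladium carbonylation is well established but carries its own chemoselectivity problems; the chosen plan needs no metal and no gas, though its key step is less tested.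

Alternative 3: The cut is O1–C2, with a methoxyl oxygen as latent O1, plus a C3–iodine bond. Forward, ICl would activate the alkyne of 1-(2,3,4,5,6-pentamethoxyphenyl)-3-phenylprop-2-yn-1-one A10. An ortho methoxyl oxygen attacks the phenyl-bearing carbon (six-endo-dig), and chloride removes the methyl group from the oxonium ion, so that the product would be 3-iodo-5,6,7,8-tetramethoxyflavone A9. A10 should come from pentamethoxybenzene A11, the methyl ether of 4, by metalation of its single C–H and acylation with N-methoxy-N-methyl-3-phenylprop-2-ynamide A12. A9 would be converted into 12 by copper-mediated methoxylation (NaOMe, CuBr).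
- In favour: the two ortho methoxyls of A10 are equivalent, no free phenol and no ring-A C–H are present, and the iodine of A9 sits exactly where the last methoxyl is needed.
- Against: exchanging a vinylic carbon–iodine bond for methoxyl at the α-position of a vinylogous ester competes with conjugate attack of methoxide at C2 and with reduction of the carbon–iodine bond. ICl is also an oxidant towards a pentaoxygenated ring.
- Comparison: on step count the alternative is somewhat better (about five steps from 1), and the electrophilic ring closure is a well-established reaction type, so that step is more secure than the chosen key step. The chosen plan is better only in that the C3 oxygen arrives with the ring-forming bond and no halogen–oxygen exchange on the pyranone is needed. On mechanism the two are complementary: electrophilic alkyne activation there, nucleophilic carbene catalysis here.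

Key step: step 6

Remark on the chemistry: the two aldehydes of 9 are not interchangeable as acyl donors. An acyl anion equivalent at the aliphatic aldehyde has the aryloxy oxygen in the β-position and can expel it, so the donor role is assigned to the aryl aldehyde and catalyst, base and solvent are chosen for that. The route is racemic because C2 and C3 are flattened in step 7.

Step 1
Reactants: 1 1,2,3,4-tetramethoxybenzene
Product: 4 2,3,4,5-tetramethoxyphenol, via aryllithium 2 (not isolated), via lithium aryltrimethoxyborate 3 (not isolated)
Conditions: n-BuLi, TMEDA, THF, 0 °C; B(OMe)3, −78 °C → rt; AcOH, 30% H2O2, 0 °C → rt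
Reagents that add atoms: hydrogen peroxide, OO
Why: Directed ortho-metalation followed by borylation and oxidation of the carbon–boron bond (1,2-shift of the aryl group from boron to oxygen); the two C–H positions of 1 are equivalent and ortho to a methoxyl, so only one aryl anion can form.

Step 2
Reactants: 4 2,3,4,5-tetramethoxyphenol
Product: 5 2-hydroxy-3,4,5,6-tetramethoxybenzaldehyde
Conditions: MgCl2, Et3N, (CH2O)n, MeCN, reflux; then 1 M HCl
Reagents that add atoms: paraformaldehyde (source of formaldehyde), C=O
Why: Magnesium-mediated ortho-formylation of a phenol (Casnati–Skattebøl reaction): the magnesium phenoxide delivers formaldehyde to the ortho carbon and a second formaldehyde oxidises the hydroxymethyl group by hydride transfer; the only unsubstituted ring carbon of 4 is that ortho position.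

Step 3
Reactants: 5 2-hydroxy-3,4,5,6-tetramethoxybenzaldehyde; 6 methyl 2-bromo-2-phenylacetate (racemic)
Product: 7 methyl 2-(2-formyl-3,4,5,6-tetramethoxyphenoxy)-2-phenylacetate (racemic)
Conditions: K2CO3, DMF, rt
Reagents that add atoms: none
Why: Williamson ether synthesis: the phenoxide displaces bromide from the activated secondary benzylic α-bromo ester by SN2 at room temperature, where the mild base should not yet engage the acidic α-CH of the product; the new C2 centre is formed racemic.

Step 4
Reactants: 7 methyl 2-(2-formyl-3,4,5,6-tetramethoxyphenoxy)-2-phenylacetate
Product: 8 2-[2-(hydroxymethyl)-3,4,5,6-tetramethoxyphenoxy]-2-phenylethan-1-ol (racemic)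
Conditions: LiAlH4, THF, 0 °C; then H2O, 15% aq NaOH
Reagents that add atoms: none
Why: Hydride reduction of the aldehyde and the ester in one operation; aryl methyl ethers and the benzylic aryl ether are inert to LiAlH4, and the basic work-up spares the acid-labile benzylic carbinol.

Step 5
Reactants: 8 2-[2-(hydroxymethyl)-3,4,5,6-tetramethoxyphenoxy]-2-phenylethan-1-ol
Product: 9 2-(2-formyl-3,4,5,6-tetramethoxyphenoxy)-2-phenylacetaldehyde (racemic)
Conditions: IBX, DMSO, rt; aqueous work-up, used crude at once
Reagents that add atoms: none
Why: Hypervalent-iodine oxidation of both primary alcohols (ligand exchange at iodine, then elimination) stops at the aldehyde; the medium has no chloride, strong acid or amine base, which suits the ionisable trialkoxybenzylic carbinol and the enolisable α-aryloxy aldehyde.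

Step 6
Reactants: 9 2-(2-formyl-3,4,5,6-tetramethoxyphenoxy)-2-phenylacetaldehyde
Product: 10 3-hydroxy-5,6,7,8-tetramethoxy-2-phenylchroman-4-one (3-hydroxy-5,6,7,8-tetramethoxyflavanone; racemic, cis/trans mixture at C2/C3)
Conditions: 2-(pentafluorophenyl)-6,7-dihydro-5H-pyrrolo[2,1-c][1,2,4]triazol-2-ium tetrafluoroborate (20 mol %), DBU (15 mol %), toluene (0.02 M), rt, Ar
Reagents that add atoms: none
Why: Intramolecular crossed benzoin (acyloin) reaction under N-heterocyclic carbene catalysis: the triazolylidene adds to the aryl aldehyde carbon C4, proton transfer gives the Breslow intermediate (an enaminol, the acyl anion equivalent), its carbon attacks the aliphatic aldehyde carbon C3, and collapse of the adduct releases the carbene and the C4 ketone. The closest known reaction type is the carbene-catalysed cyclisation of 2-(2-oxoalkoxy)benzaldehydes and of tethered dialdehydes to six-membered α-ketols, where the salicylaldehyde-derived formyl group is the donor across the same O–C tether. Ring C closes in a 6-exo-trig mode, the attacked C3=O bond lying outside the new ring C4–C4a–C8a–O1–C2–C3. The new stereocentre C3 is set under substrate control by C2 (phenyl pseudo-equatorial in a chair-like transition state, C3 epimerisable afterwards), but its configuration does not matter because C2 and C3 both become sp2 in step 7. The selectivity needed is chemoselectivity: donor formation at the aryl aldehyde and not at the aliphatic one (whose acyl anion equivalent could expel the β-aryloxy oxygen in an internal redox fragmentation), C–C bond formation and not aldol attack of the C2 enolate on the aryl aldehyde, and ring closure and not dimerisation. The substrate contributes the more acidic benzylic C–H of the aryl aldehyde adduct, the α-branching of the aliphatic aldehyde and the ortho tether that holds both carbonyls within reach; the conditions contribute an acidic precatalyst that needs only substoichiometric DBU (no free base for enolisation or for ring opening of 10), a non-polar solvent that disfavours expulsion of an aryloxide, and dilution. If the donor role were reversed and the ring still closed, nothing would be lost, because the transposed ketol would be oxidised through the same enediol in step 7.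

Step 7
Reactants: 10 3-hydroxy-5,6,7,8-tetramethoxy-2-phenylchroman-4-one
Product: 11 3-hydroxy-5,6,7,8-tetramethoxy-2-phenyl-4H-chromen-4-one (3-hydroxy-5,6,7,8-tetramethoxyflavone)
Conditions: I2 (10 mol %), DMSO, 100 °C
Reagents that add atoms: none
Why: Iodine-catalysed dehydrogenation with DMSO as terminal oxidant: enolisation of the ketol towards C3, oxidation of the resulting enediol by iodine and tautomerisation towards C2 place the double bond between C2 and C3, and DMSO reoxidises HI to I2; both stereocentres disappear.

Step 8
Reactants: 11 3-hydroxy-5,6,7,8-tetramethoxy-2-phenyl-4H-chromen-4-one
Product: 12 3,5,6,7,8-pentamethoxy-2-phenyl-4H-chromen-4-one (3,5,6,7,8-pentamethoxyflavone)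
Conditions: MeI, K2CO3, acetone, reflux
Reagents that add atoms: iodomethane, CI
Why: Williamson O-alkylation of the acidic enolic 3-hydroxyl; all other oxygens are already capped, so a single methylation gives the target.

Compound list

1 | 1,2,3,4-tetramethoxybenzene | COc1ccc(OC)c(OC)c1OC | starting material
2 | (2,3,4,5-tetramethoxyphenyl)lithium | [Li]c1cc(OC)c(OC)c(OC)c1OC | intermediate
3 | lithium trimethoxy(2,3,4,5-tetramethoxyphenyl)borate | [Li+].CO[B-](OC)(OC)c1cc(OC)c(OC)c(OC)c1OC | intermediate
4 | 2,3,4,5-tetramethoxyphenol | COc1cc(O)c(OC)c(OC)c1OC | intermediate
5 | 2-hydroxy-3,4,5,6-tetramethoxybenzaldehyde | COc1c(OC)c(OC)c(C=O)c(O)c1OC | intermediate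
6 | methyl 2-bromo-2-phenylacetate (racemic) | COC(=O)C(Br)c1ccccc1 | starting material
7 | methyl 2-(2-formyl-3,4,5,6-tetramethoxyphenoxy)-2-phenylacetate (racemic) | COC(=O)C(Oc1c(C=O)c(OC)c(OC)c(OC)c1OC)c1ccccc1 | intermediate
8 | 2-[2-(hydroxymethyl)-3,4,5,6-tetramethoxyphenoxy]-2-phenylethan-1-ol (racemic) | OCC(Oc1c(CO)c(OC)c(OC)c(OC)c1OC)c1ccccc1 | intermediate
9 | 2-(2-formyl-3,4,5,6-tetramethoxyphenoxy)-2-phenylacetaldehyde (racemic) | COc1c(OC)c(OC)c(C=O)c(OC(C=O)c2ccccc2)c1OC | intermediate
10 | 3-hydroxy-5,6,7,8-tetramethoxy-2-phenylchroman-4-one (racemic, cis/trans mixture at C2/C3) | COc1c(OC)c(OC)c2c(c1OC)OC(c1ccccc1)C(O)C2=O | intermediate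
11 | 3-hydroxy-5,6,7,8-tetramethoxy-2-phenyl-4H-chromen-4-one | COc1c(OC)c(OC)c2c(=O)c(O)c(-c3ccccc3)oc2c1OC | intermediate
12 | 3,5,6,7,8-pentamethoxy-2-phenyl-4H-chromen-4-one (achiral) | COc1c(OC)c(OC)c2c(=O)c(OC)c(-c3ccccc3)oc2c1OC | target

Total step count: 8. Longest linear sequence: 8 steps, from 1 to 12 (6 is purchased and enters at step 3).

Steps least certain to work

Step 6 (key step). The most likely failure is that the carbene engages the more electrophilic aliphatic aldehyde and the resulting acyl anion equivalent fragments by loss of the aryloxy group, which is a good leaving group because of its ortho-formyl substituent and the conjugation gained with the phenyl ring. The second risk is base-mediated aldol closure of a five-membered ring through the C2 enolate before the carbene pathway acts. A fallback using known chemistry starts from 9 and avoids any anion or enaminol at C3. Reductive pinacol cyclisation with SmI2 (THF, t-BuOH, −78 °C) should put the first electron on the aryl aldehyde, whose ketyl has no leaving group in the β-position and adds to C3, giving 5,6,7,8-tetramethoxy-2-phenylchromane-3,4-diol F1. Oxidation of both carbinols with IBX in DMSO would give 5,6,7,8-tetramethoxy-2-phenylchromane-3,4-dione F2, which tautomerises towards C2. The fallback rejoins the route at 11, and step 8 follows.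

Step 5. The risk is decomposition during the double oxidation and isolation: ionisation of the very electron-rich benzylic carbinol before it is oxidised, and enolisation, hydration or self-condensation of the α-aryloxy-α-phenyl aldehyde once it has formed. The fallback starts from 7 and avoids both the diol and the double oxidation. The aryl aldehyde is protected (MeOH, HC(OMe)3, cat. TsOH) as methyl 2-[2-(dimethoxymethyl)-3,4,5,6-tetramethoxyphenoxy]-2-phenylacetate F3. The ester is reduced only to the aldehyde stage with i-Bu2AlH (toluene, −78 °C) to give 2-[2-(dimethoxymethyl)-3,4,5,6-tetramethoxyphenoxy]-2-phenylacetaldehyde F4. The very labile electron-rich aryl acetal is then opened with wet acetone and pyridinium tosylate immediately before the cyclisation. The fallback rejoins the route at 9.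

Step 3. The risk is that O-alkylation of the hindered, hydrogen-bonded phenoxide is slow enough for the base to deprotonate the acidic α-CH of the product, which would then add to the ortho-formyl group in an intramolecular aldol closure. The fallback reverses the order of bond formation and starts from 4, which has no aldehyde. Alkylation of 4 with 6 (K2CO3, DMF) gives methyl 2-phenyl-2-(2,3,4,5-tetramethoxyphenoxy)acetate F5. Rieche formylation (Cl2CHOMe, TiCl4, CH2Cl2, −20 °C) then introduces the formyl group at the one free position of the pentaoxygenated ring. The fallback rejoins the route at 7.

Step 7. The risk is that HI formed during the oxidation causes loss of the C5 methyl group, assisted by chelation to the C4 carbonyl, or that the ketol undergoes ring opening and contraction before it is dehydrogenated. The fallback starts from 10 and changes the order of events. The C3 hydroxyl is methylated under neutral conditions (MeI, Ag2O, CH2Cl2) to 3,5,6,7,8-pentamethoxy-2-phenylchroman-4-one F6, which no longer has the free ketol. Dehydrogenation across C2–C3 with DDQ (dioxane, reflux), a known flavanone-to-flavone conversion, follows. The fallback rejoins the route at 12.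

Further compounds

F1 | step 6 | 5,6,7,8-tetramethoxy-2-phenylchromane-3,4-diol (racemic diastereomer mixture) | COc1c(OC)c(OC)c2c(c1OC)OC(c1ccccc1)C(O)C2O
F2 | step 6 | 5,6,7,8-tetramethoxy-2-phenylchromane-3,4-dione (racemic) | COc1c(OC)c(OC)c2c(c1OC)OC(c1ccccc1)C(=O)C2=O
F3 | step 5 | methyl 2-[2-(dimethoxymethyl)-3,4,5,6-tetramethoxyphenoxy]-2-phenylacetate (racemic) | COC(=O)C(Oc1c(C(OC)OC)c(OC)c(OC)c(OC)c1OC)c1ccccc1
F4 | step 5 | 2-[2-(dimethoxymethyl)-3,4,5,6-tetramethoxyphenoxy]-2-phenylacetaldehyde (racemic) | O=CC(Oc1c(C(OC)OC)c(OC)c(OC)c(OC)c1OC)c1ccccc1
F5 | step 3 | methyl 2-phenyl-2-(2,3,4,5-tetramethoxyphenoxy)acetate (racemic) | COC(=O)C(Oc1cc(OC)c(OC)c(OC)c1OC)c1ccccc1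
F6 | step 7 | 3,5,6,7,8-pentamethoxy-2-phenylchroman-4-one (racemic, cis/trans mixture) | COc1c(OC)c(OC)c2c(c1OC)OC(c1ccccc1)C(OC)C2=O
A1 | alternative 1 | 5-hydroxy-3,6,7,8-tetramethoxyflavone | COc1c(OC)c(O)c2c(=O)c(OC)c(-c3ccccc3)oc2c1OC
A2 | alternative 1 | 6,8-dibromo-5-hydroxy-3,7-dimethoxyflavone | COc1c(Br)c(O)c2c(=O)c(OC)c(-c3ccccc3)oc2c1Br
A3 | alternative 1 | 5-hydroxy-3,7-dimethoxyflavone | COc1cc(O)c2c(=O)c(OC)c(-c3ccccc3)oc2c1
A4 | alternative 1 | galangin (3,5,7-trihydroxyflavone) | Oc1cc(O)c2c(=O)c(O)c(-c3ccccc3)oc2c1
A5 | alternative 2 | 5,6,7,8-tetramethoxyflavone | COc1c(OC)c(OC)c2c(=O)cc(-c3ccccc3)oc2c1OC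
A6 | alternative 2 | 2-iodo-3,4,5,6-tetramethoxyphenol | COc1c(OC)c(OC)c(I)c(O)c1OC
A7 | alternative 2 | phenylacetylene | C#Cc1ccccc1
A8 | alternative 2 | carbon monoxide | [C-]#[O+]
A9 | alternative 3 | 3-iodo-5,6,7,8-tetramethoxyflavone | COc1c(OC)c(OC)c2c(=O)c(I)c(-c3ccccc3)oc2c1OC
A10 | alternative 3 | 1-(2,3,4,5,6-pentamethoxyphenyl)-3-phenylprop-2-yn-1-one | COc1c(OC)c(OC)c(C(=O)C#Cc2ccccc2)c(OC)c1OC
A11 | alternative 3 | pentamethoxybenzene | COc1cc(OC)c(OC)c(OC)c1OC
A12 | alternative 3 | N-methoxy-N-methyl-3-phenylprop-2-ynamide | CON(C)C(=O)C#Cc1ccccc1
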